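Ring C (flavanone numbering) is opened at the aryl ether bond O1–C8a and at C2–C3, that is, as a formal asymmetric hetero-[4+2]. The plan exploits the fact that C8a is the β-carbon of the vinylogous acyl unit C4(=O)–C4a=C8a of ring A. With fluorine on C8a, and iodine on C6 and C8 (para/ortho to it), C8a becomes an addition–elimination acceptor. The precursor is an open "benzo-Danishefsky diene", the enol silane of a 2-fluoro-3,5-diiodoacetophenone, plus an iodinated benzaldehyde. In one flask a catalytic enantioselective Mukaiyama aldol sets C2. Catalytic fluoride then passes the silylated O1 onto C8a and closes ring C, releasing only Me3SiF. One threefold Stille coupling then installs all prenyl groups.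

Key step: step 6

Assumption: the L-tryptophan-derived oxazaborolidinone is taken to direct enol silanes to the Re face of aromatic aldehydes, so the D-tryptophan-derived antipode is specified for the Si-face attack that gives S at C2; if a model aldol shows the opposite sense, the antipode is used.

Step 1
Reactants: 1 5-fluororesorcinol
Product: 2 1-(2-fluoro-4,6-dihydroxyphenyl)ethan-1-one
Conditions: AcOH, fused ZnCl2, 140 °C
Reagents that add atoms: acetic acid CC(=O)O
Why: Nencki reaction (ZnCl2-mediated Friedel–Crafts C-acylation): the acylium equivalent attacks C4 of the resorcinol, which is para to one hydroxyl and ortho to the other and is less crowded than C2 between the two hydroxyls, so the fluorine ends up ortho to the new acetyl group.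

Step 2
Reactants: 2 1-(2-fluoro-4,6-dihydroxyphenyl)ethan-1-one
Product: 3 1-(2-fluoro-4,6-dihydroxy-3,5-diiodophenyl)ethan-1-one
Conditions: NIS (2.1 equiv), MeCN, 0 °C to rt
Reagents that add atoms: N-iodosuccinimide O=C1CCC(=O)N1I
Why: Electrophilic aromatic iodination: the only two free ring positions are each ortho/para to both hydroxyls and far more nucleophilic than the acetyl enol, so exhaustive iodination has no regiochemical alternative.

Step 3
Reactants: 3 1-(2-fluoro-4,6-dihydroxy-3,5-diiodophenyl)ethan-1-one
Product: 4 1-[2-fluoro-3,5-diiodo-4,6-bis(methoxymethoxy)phenyl]ethan-1-one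
Conditions: NaH (2.2 equiv), MOMCl (2.5 equiv), DMF, 0 °C
Reagents that add atoms: chloromethyl methyl ether COCCl
Why: Williamson-type O-alkylation of the bis-phenoxide gives the two MOM acetals, NaH being strong enough to break the hydrogen bond of the hydroxyl ortho to the acetyl group, and the cold, fast alkylation leaves the C–F bond untouched.

Step 4
Reactants: 4 1-[2-fluoro-3,5-diiodo-4,6-bis(methoxymethoxy)phenyl]ethan-1-one
Product: 5 trimethylsilyl enol ether of 4 (1-aryl-1-trimethylsilyloxyethene)
Conditions: LiHMDS, THF, −78 °C; TMSCl, −78 to 0 °C; non-aqueous work-up (pentane, filtration)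
Reagents that add atoms: chlorotrimethylsilane C[Si](C)(C)Cl
Why: Kinetic deprotonation of the only enolisable position followed by O-silylation (silyl enol ether formation) gives the diene equivalent, the hindered amide base attacking neither C–F nor C–I at −78 °C.

Step 5
Reactants: 6 4-hydroxy-3-iodobenzaldehyde
Product: 7 3-iodo-4-(methoxymethoxy)benzaldehyde
Conditions: NaH, MOMCl, DMF, 0 °C
Reagents that add atoms: chloromethyl methyl ether COCCl
Why: Williamson-type O-alkylation of the phenoxide installs the same acid-labile MOM acetal as on ring A so that one final operation removes all three.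

Step 6
Reactants: 5 trimethylsilyl enol ether of 4; 7 3-iodo-4-(methoxymethoxy)benzaldehyde (slight excess)
Product: 9 (2S)-6,8-diiodo-2-[3-iodo-4-(methoxymethoxy)phenyl]-5,7-bis(methoxymethoxy)chroman-4-one, via silyl aldol 8 (not isolated)
Conditions: B-butyl oxazaborolidinone from N-tosyl-D-tryptophan and n-BuB(OH)2 (20 mol %), EtCN, −78 °C; then tetrabutylammonium difluorotriphenylsilicate (30 mol %), THF, −78 to −20 °C; pH 7 buffer
Reagents that add atoms: none
Why: Stage 1 is a catalytic enantioselective Mukaiyama aldol in which the boron Lewis acid binds aldehyde 7, its indole shields the Re face and the terminal CH2 of 5 attacks the Si face with silyl transfer, so the catalyst alone sets C2 as S in 8. Stage 2 is a fluoride-catalysed silyl ether/aryl fluoride SNAr: fluoride strips Me3Si from O1, the alkoxide adds to C8a, the charge is taken up by C4=O through C4a and by the iodine-bearing C6 and C8, and loss of fluoride restores ring A and carries the chain, Me3SiF being the only by-product. Taken together the sequence is the stepwise (aldol, then addition–elimination) version of a Danishefsky-diene hetero-Diels–Alder reaction, with C3=C4(OSi)–C4a=C8a(F) as the diene and fluoride in the role of the methoxy leaving group. Ring C closes in a 6-endo-trig addition–elimination, and because the C2–O1 bond is never broken the aldol configuration is carried into 9. The step needs attack at C8a–F rather than at C5–OMOM, and closure must outrun retro-aldol or E1cB loss from the free alkoxide. This is secured by fluoride as by far the better nucleofuge, by the two iodines ortho/para and the two acetal oxygens meta to C8a, and by low temperature and a low stationary alkoxide concentration.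

Step 7
Reactants: 9 (2S)-6,8-diiodo-2-[3-iodo-4-(methoxymethoxy)phenyl]-5,7-bis(methoxymethoxy)chroman-4-one
Product: 10 (2S)-5,7-bis(methoxymethoxy)-2-[4-(methoxymethoxy)-3-(3-methylbut-2-enyl)phenyl]-6,8-bis(3-methylbut-2-enyl)chroman-4-one
Conditions: prenylSnBu3 (4 equiv), Pd2(dba)3 (5 mol %), AsPh3 (20 mol %), CuI (20 mol %), DMF, 60 °C
Reagents that add atoms: tributyl(3-methylbut-2-en-1-yl)stannane CC(C)=CC[Sn](CCCC)(CCCC)CCCC
Why: Threefold Stille cross-coupling: aryl iodides undergo oxidative addition under neutral, base-free conditions that cannot open or epimerise the flavanone, and C–C reductive elimination at the unsubstituted allyl terminus should give the linear prenyl groups.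

Step 8
Reactants: 10 (2S)-triprenyl flavanone tris-MOM ether
Product: 11 (2S)-5,7-dihydroxy-2-[4-hydroxy-3-(3-methylbut-2-enyl)phenyl]-6,8-bis(3-methylbut-2-enyl)chroman-4-one (target)
Conditions: aq. HCl (3 M, cat.), MeOH, 45 °C, short contact time
Reagents that add atoms: none
Why: Acid-catalysed acetal exchange with methanol (MOM cleavage) frees the three phenols under conditions customary for prenylated flavanones, kept short and mild so that neither the C2–O1 bond ionises nor the phenols add to the prenyl alkenes.

Compound list
1 | 5-fluororesorcinol | Oc1cc(O)cc(F)c1 | starting material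
2 | 1-(2-fluoro-4,6-dihydroxyphenyl)ethan-1-one | CC(=O)c1c(O)cc(O)cc1F | intermediate
3 | 1-(2-fluoro-4,6-dihydroxy-3,5-diiodophenyl)ethan-1-one | CC(=O)c1c(O)c(I)c(O)c(I)c1F | intermediate
4 | 1-[2-fluoro-3,5-diiodo-4,6-bis(methoxymethoxy)phenyl]ethan-1-one | CC(=O)c1c(OCOC)c(I)c(OCOC)c(I)c1F | intermediate
5 | trimethylsilyl enol ether of 4 | C=C(O[Si](C)(C)C)c1c(OCOC)c(I)c(OCOC)c(I)c1F | intermediate
6 | 4-hydroxy-3-iodobenzaldehyde | O=Cc1ccc(O)c(I)c1 | starting material
7 | 3-iodo-4-(methoxymethoxy)benzaldehyde | O=Cc1ccc(OCOC)c(I)c1 | intermediate
8 | (3S)-1-[2-fluoro-3,5-diiodo-4,6-bis(methoxymethoxy)phenyl]-3-[3-iodo-4-(methoxymethoxy)phenyl]-3-(trimethylsilyloxy)propan-1-one (silyl aldol, not isolated) | COCOc1ccc(cc1I)[C@H](CC(=O)c1c(OCOC)c(I)c(OCOC)c(I)c1F)O[Si](C)(C)C | intermediate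
9 | (2S)-6,8-diiodo-2-[3-iodo-4-(methoxymethoxy)phenyl]-5,7-bis(methoxymethoxy)chroman-4-one | COCOc1ccc(cc1I)[C@@H]1CC(=O)c2c(OCOC)c(I)c(OCOC)c(I)c2O1 | intermediate
10 | (2S)-5,7-bis(methoxymethoxy)-2-[4-(methoxymethoxy)-3-(3-methylbut-2-enyl)phenyl]-6,8-bis(3-methylbut-2-enyl)chroman-4-one | COCOc1ccc(cc1CC=C(C)C)[C@@H]1CC(=O)c2c(OCOC)c(CC=C(C)C)c(OCOC)c(CC=C(C)C)c2O1 | intermediate
11 | (2S)-5,7-dihydroxy-2-[4-hydroxy-3-(3-methylbut-2-enyl)phenyl]-6,8-bis(3-methylbut-2-enyl)chroman-4-one | CC(C)=CCc1cc([C@@H]2CC(=O)c3c(O)c(CC=C(C)C)c(O)c(CC=C(C)C)c3O2)ccc1O | target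

Total step count: 8. Longest linear sequence: 7 (steps 1, 2, 3, 4, 6, 7, 8).

Steps most likely to fail

1. Step 6. After desilylation the free alkoxide may fragment by retro-aldol and recombine without catalyst control, which erodes the enantiomeric purity. It may also lose the oxygen by E1cB before it reaches C8a. In addition, the aldol stage may be sluggish with the electron-rich aldehyde.
   - The fallback sets out from 5 and 7 and returns at 9, and it closes the ring at the alcohol oxidation level.
   - The aldol stage alone is run and quenched with dilute acid to give the free (S)-aldol F1.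
   - NaBH4 in MeOH reduces C4=O to the 1,3-diol F2. Both C4 epimers are carried on, because this centre is erased later.
   - NaH in DMF then closes O1–C8a by plain alkoxide SNAr on the diiodo-activated fluoroarene to give the flavan-4-ol F3. No carbonyl is left to support retro-aldol or elimination.
   - Dess–Martin oxidation of the remaining C4 carbinol gives 9.

2. Step 7. Coupling may stall at the C6–I bond, which is flanked by two acetal oxygens. Allyl inversion may give branched (1,1-dimethylallyl) groups, or protodeiodination may compete.
   - The fallback sets out from 9 and returns at 10, and it builds the trisubstituted alkenes in a separate operation.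
   - Threefold Stille allylation with the smaller and regiochemically unambiguous allyltributylstannane gives the triallyl flavanone F4.
   - Threefold olefin cross-metathesis with excess 2-methyl-2-butene and a second-generation ruthenium alkylidene converts all allyl groups into prenyl groups and gives 10.

3. Step 8. Under acid the liberated phenols may add to the neighbouring prenyl alkenes (chroman formation), and prolonged exposure may ionise the benzylic C2–O1 bond.
   - The fallback sets out from 9 and returns at 11, and it reverses the order so that no prenyl group ever meets acid.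
   - The MOM groups are removed from 9 with HCl in MeOH while only iodides are present, which gives the (S)-triiodo triphenol F5.
   - The neutral threefold Stille prenylation, which tolerates free phenols, is then run on F5 with excess stannane and delivers 11 directly.

Further compounds
F1 | step 6 | (3S)-1-[2-fluoro-3,5-diiodo-4,6-bis(methoxymethoxy)phenyl]-3-hydroxy-3-[3-iodo-4-(methoxymethoxy)phenyl]propan-1-one | COCOc1ccc(cc1I)[C@H](CC(=O)c1c(OCOC)c(I)c(OCOC)c(I)c1F)O
F2 | step 6 | 1-[2-fluoro-3,5-diiodo-4,6-bis(methoxymethoxy)phenyl]-3-[3-iodo-4-(methoxymethoxy)phenyl]propane-1,3-diol, S at the B-ring carbinol, both epimers at the A-ring carbinol | COCOc1ccc(cc1I)[C@H](CC(O)c1c(OCOC)c(I)c(OCOC)c(I)c1F)O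
F3 | step 6 | (2S)-6,8-diiodo-2-[3-iodo-4-(methoxymethoxy)phenyl]-5,7-bis(methoxymethoxy)chroman-4-ol, both C4 epimers | COCOc1ccc(cc1I)[C@@H]1CC(O)c2c(OCOC)c(I)c(OCOC)c(I)c2O1
F4 | step 7 | (2S)-6,8-diallyl-2-[3-allyl-4-(methoxymethoxy)phenyl]-5,7-bis(methoxymethoxy)chroman-4-one | COCOc1ccc(cc1CC=C)[C@@H]1CC(=O)c2c(OCOC)c(CC=C)c(OCOC)c(CC=C)c2O1
F5 | step 8 | (2S)-5,7-dihydroxy-2-(4-hydroxy-3-iodophenyl)-6,8-diiodochroman-4-one | Oc1ccc(cc1I)[C@@H]1CC(=O)c2c(O)c(I)c(O)c(I)c2O1
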